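## Structural features

The target is a trans-3,4-disubstituted γ-butyrolactone (ring A: O1, C2 carbonyl, C3, C4, C5). C3 carries a 4-hydroxy-3-methoxybenzyl group (guaiacyl, ring C) and C4 a 4-hydroxy-3,5-dimethoxybenzyl group (syringyl, ring B); the three rings are joined only through the two benzylic CH2 groups. C3 and C4 are adjacent stereocentres, both R, and there are no others. C3 lies α to the lactone carbonyl and can be epimerized by base, although the trans arrangement is the more stable one. The lactone opens with nucleophiles, and the two free phenols, above all the one of ring B, are easily oxidized. The real difficulty is placing two nearly identical benzyl groups on the correct carbons of a four-carbon chain with control of absolute configuration. Each benzylic CH2 is a one-carbon branch on C3 or C4, so C2–C3–C4–C5 with its two branches is the skeleton of 2,3-dimethylsuccinic acid. The key step exploits this: with C2 as an 8-aminoquinoline amide, the branch carbon on C3 is a β-methyl group whose C–H bond is exchanged for ring C.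

## Logic of the disconnections

18 to 17: the two phenol O–CH2Ph bonds are cut. Free phenols would not survive the silver and palladium oxidants used earlier, and benzyl ethers come off last under neutral hydrogenolysis. The demand is that hydrogenolysis spares the lactone and the two aryl–CH2–C bonds, which carry no oxygen and are inert.

17 to 15: the acyl–O1 bond of ring A is cut, the carbonyl being returned to the nitrogen of 12 and O1 to silicon. This removes the ring and shows that the directing group of the key step is also the leaving group of the lactonization. Silyl ether cleavage and ring closure are planned as one acid-mediated operation through 16. The demand is an N-to-O acyl transfer that does not disturb C3.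

15 to 14 and 5: the bond between the benzylic carbon on C3 and ring C is cut. The benzylic carbon then becomes a methyl group β to the amide carbonyl, the position a five-membered palladacycle reaches. Ring C enters whole and no stereocentre is created. The demand is a single arylation at the primary C–H bond with both existing stereocentres retained.

14 to 13, and 13 to 11 and 12: the Si–O bond and then the amide N–C bond are cut, which re-forms a lactone. In 11 the C2 carbonyl and the C5 oxygen are already differentiated and the compound is stable to storage. The demand is that 13 is silylated before it can close again with loss of 12. The tert-butyldimethylsilyl group is chosen because it should withstand acetate at 100 °C and still fall to the acid that later closes the ring.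

11 to 9: the acyl–O bond is cut and C5 is raised to the carboxyl level. The carboxyl that later becomes C5 first serves as the directing group for the arylation on its own side, so the site of arylation and the site of reduction are tied together. The demand is a reduction of the acid in the presence of the methyl ester; 10 then closes by itself.

9 to 8 and 3: the bond between the benzylic carbon on C4 and ring B is cut. This leaves a methyl group β to a free carboxylate. The demand is carboxylate-directed palladation of a primary C–H bond in an acid that has an α-hydrogen, with the ester not competing as a director.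

8 to 6: the ester O–CH3 bond is cut. Because 6 is C2-symmetric, opening of 7 with methanol can give only one half-ester, and both stereocentres are bought in one building block. The demand is anhydride formation without epimerization.

3 to 2 to 1, and 5 to 4: the benzyl–O bonds and the C–I bond of ring B are cut. Both aryl iodides then derive from simple phenols. The demand is iodination para to the hydroxyl of an oxidation-prone phenol.

## Other disconnections considered

Alternative 1: The cut is the C3–C4 bond, made together with two C–O bonds. Ferulic acid A2 and sinapyl alcohol A3 would be oxidized by a laccase under air, beside a dirigent protein, to phenoxy radicals that join at their β-carbons. The two quinone methides are then trapped, the carboxyl at the syringyl benzylic carbon and the hydroxyl at the guaiacyl benzylic carbon, giving the cis-fused furofuranone A1. Hydrogenolysis of the two benzylic C–O bonds of A1 and re-closure of the lactone on the primary hydroxyl would lead to 18; the cis ring fusion of A1 maps onto the trans lactone.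
- In its favour: the whole skeleton and both stereocentres arise in one operation from two unprotected C6–C3 units, without protecting groups or silver. Which partner is the acid fixes the guaiacyl group on the carbonyl side.
- Against it here: the two homo-couplings compete with the cross-coupling, and the guaiacyl radical has further reactive positions. A dirigent protein that guides this mixed pair to one enantiomer of A1 cannot be assumed, so absolute configuration would rest on an unproven biocatalyst.
- Comparison: on structure, both readings fit (two C6–C3 halves against a C4 core with aryl groups added last). On mechanism, radical–radical coupling offers little handle for chemo- and enantiocontrol, whereas the chelate in 14 defines the reacting site. On step economy the alternative is clearly the better, about three steps against eleven.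

Alternative 2: The cut removes ring B at the two ring bonds between the methoxy-bearing carbons and the neighbouring CH carbons. 1,3-Dimethoxyacetone A5 would condense through both α-carbons with the two termini of the vinamidinium salt A6 under a strong alkoxide base. Loss of two dimethylamine units aromatizes to the phenol A4, whose phenol carbon is the former ketone carbon; debenzylation of A4 gives 18.
- In its favour: the syringyl substitution pattern is built with unambiguous regiochemistry, so the para-iodination of an oxidation-prone phenol (step 1) is avoided. On this point it is the better plan. The syringyl phenol also arrives free, leaving one benzyl ether to remove.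
- Against it here: the annulation creates no stereocentre. C3 and C4 must come from a separate asymmetric synthesis of the acid A7, from which A6 would be made by Vilsmeier-type formylation with decarboxylation. The lactone with its enolizable C3–H must then survive a chloroiminium reagent and an alkoxide, which invites ring opening or attack of the lactone enolate on A6.
- Comparison: on structure, the key step is spent on the part that is easiest to buy. On mechanism, the ionic condensation is well understood and metal-free, equal in reliability on simple ketones but less secure beside a base-sensitive lactone. On step economy, A7 alone should need about as many steps as the whole chosen route, so this plan is longer.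

Alternative 3: The cut is the C4–C5 bond. The (bromomethyl)dimethylsilyl ether A9 of a γ-hydroxy enoate would be treated with a tin hydride and an azo initiator. The silylmethyl radical closes 5-exo-trig on the enoate β-carbon and gives the oxasilacyclopentane A8, with the new bond trans to the aryl group. Tamao oxidation of the C–Si bond, lactonization on the primary hydroxyl, hydrogenolysis of the benzylic C–O bond together with the benzyl ethers, and base equilibration at C3 would complete 18.
- In its favour: the silicon tether is dependable, the closure is fast, and C4 is relayed predictably from a benzylic carbinol available by asymmetric reduction. In reliability of the C–C bond formation it is the equal of, or better than, the two C–H arylations.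
- Against it here: C3 is not controlled in the hydrogen-atom transfer and is left to thermodynamics. The controlling carbinol centre is destroyed afterwards. After oxidation two hydroxyl groups are both γ to the ester, so the lactonization must choose. Tin is used in stoichiometric amount.
- Comparison: on structure, the target is read as a hydroxymethylated enoate, against a diarylated succinate in the chosen plan. On mechanism, the radical chain is robust, while the chosen plan carries C3 unchanged from 6 and need not correct it. On step economy, A9 needs about five or six steps and five more follow, so the count is equal or slightly higher.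

Key step: step 9

Remark: (2R,3R)-2,3-dimethylsuccinic acid 6 is taken as a purchasable single enantiomer; if only the racemate is at hand it would be resolved as a diastereomeric amine salt before step 4.

## Route

Step 1
Reactants: 1 2,6-dimethoxyphenol
Product: 2 4-iodo-2,6-dimethoxyphenol
Conditions: I2 (1.05 equiv), NaHCO3, THF–H2O, 0 °C to rt
Reagents that add atoms: iodine (II)
Why: Electrophilic aromatic iodination through the phenoxide; both ortho positions carry methoxy groups, so the hydroxyl directs to the para carbon, and the bicarbonate buffer keeps the phenoxide concentration low to limit oxidative dimerization.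

Step 2
Reactants: 2 4-iodo-2,6-dimethoxyphenol
Product: 3 2-(benzyloxy)-5-iodo-1,3-dimethoxybenzene
Conditions: BnBr, K2CO3, DMF, 60 °C
Reagents that add atoms: benzyl bromide (BrCc1ccccc1)
Why: Williamson ether synthesis; the flanked phenoxide is still nucleophilic toward benzyl bromide in DMF and the aryl iodide is inert to carbonate.

Step 3
Reactants: 4 4-iodo-2-methoxyphenol
Product: 5 1-(benzyloxy)-4-iodo-2-methoxybenzene
Conditions: BnBr, K2CO3, DMF, rt
Reagents that add atoms: benzyl bromide (BrCc1ccccc1)
Why: Williamson ether synthesis on an unhindered phenol; nothing else in the molecule reacts.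

Step 4
Reactants: 6 (2R,3R)-2,3-dimethylsuccinic acid
Product: 8 (2R,3R)-4-methoxy-2,3-dimethyl-4-oxobutanoic acid, via trans-2,3-dimethylsuccinic anhydride 7 (not isolated)
Conditions: AcCl, reflux; evaporate; MeOH, reflux
Reagents that add atoms: methanol (CO)
Why: Dehydrative cyclization to the trans anhydride followed by anhydride alcoholysis; the two carbonyls of the C2-symmetric anhydride are equivalent, so only one half-ester can form, and neither stereocentre is touched under these non-basic conditions.

Step 5
Reactants: 8 (2R,3R)-4-methoxy-2,3-dimethyl-4-oxobutanoic acid; 3 2-(benzyloxy)-5-iodo-1,3-dimethoxybenzene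
Product: 9 (2R,3R)-2-(4-benzyloxy-3,5-dimethoxybenzyl)-4-methoxy-3-methyl-4-oxobutanoic acid
Conditions: 3 (1.5 equiv), Pd(OAc)2 (10 mol %), N-acetylglycine (20 mol %), Ag2CO3 (1.5 equiv), K2CO3 (1.0 equiv), HFIP, 90 °C
Reagents that add atoms: none
Why: Ligand-enabled carboxylate-directed β-C(sp3)–H arylation of an α-branched aliphatic acid with an aryl iodide; the carboxylate holds divalent palladium so that the methyl group on its own α-carbon is metalated through a five-membered palladacycle, while the ester is a poor ligand and its methyl group is γ to the carboxylate. No stereocentre is formed and the cleaved C–H bond lies on the methyl group, so both centres are retained.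

Step 6
Reactants: 9 (2R,3R)-2-(4-benzyloxy-3,5-dimethoxybenzyl)-4-methoxy-3-methyl-4-oxobutanoic acid
Product: 11 (3R,4R)-4-(4-benzyloxy-3,5-dimethoxybenzyl)-3-methyldihydrofuran-2(3H)-one, via hydroxy ester 10 (not isolated)
Conditions: BH3·THF (1.5 equiv), THF, 0 °C to rt; MeOH; then TsOH·H2O (10 mol %), toluene, 50 °C
Reagents that add atoms: none
Why: Chemoselective borane reduction of the carboxylic acid through its acyloxyborane, which leaves the methyl ester, followed by acid-catalysed lactonization of the γ-hydroxy ester; both stereocentres are spectators and the trans lactone results.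

Step 7
Reactants: 11 (3R,4R)-4-(4-benzyloxy-3,5-dimethoxybenzyl)-3-methyldihydrofuran-2(3H)-one; 12 8-aminoquinoline
Product: 13 (2R,3R)-3-(4-benzyloxy-3,5-dimethoxybenzyl)-4-hydroxy-2-methyl-N-(quinolin-8-yl)butanamide
Conditions: AlMe3 (2.0 equiv), 12 (2.0 equiv), CH2Cl2, 0 °C to 40 °C
Reagents that add atoms: none
Why: Weinreb-type aminolysis of a lactone by the dimethylaluminium amide of 12; the Lewis-acidic, weakly basic reagent attacks the acyl carbon without enolizing the adjacent stereocentre.

Step 8
Reactants: 13 (2R,3R)-3-(4-benzyloxy-3,5-dimethoxybenzyl)-4-hydroxy-2-methyl-N-(quinolin-8-yl)butanamide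
Product: 14 (2R,3R)-3-(4-benzyloxy-3,5-dimethoxybenzyl)-4-(tert-butyldimethylsilyloxy)-2-methyl-N-(quinolin-8-yl)butanamide
Conditions: TBSCl, imidazole, DMF, rt
Reagents that add atoms: tert-butyldimethylsilyl chloride (CC(C)(C)[Si](C)(C)Cl)
Why: Imidazole-mediated silylation of the primary alcohol; the amide N–H and the quinoline nitrogen do not compete, and the silyl ether blocks re-lactonization, which would expel the directing group in the hot arylation.

Step 9
Reactants: 14 (2R,3R)-3-(4-benzyloxy-3,5-dimethoxybenzyl)-4-(tert-butyldimethylsilyloxy)-2-methyl-N-(quinolin-8-yl)butanamide; 5 1-(benzyloxy)-4-iodo-2-methoxybenzene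
Product: 15 (2R,3R)-2-(4-benzyloxy-3-methoxybenzyl)-3-(4-benzyloxy-3,5-dimethoxybenzyl)-4-(tert-butyldimethylsilyloxy)-N-(quinolin-8-yl)butanamide
Conditions: 5 (1.3 equiv), Pd(OAc)2 (10 mol %), AgOAc (1.5 equiv), toluene, 100 °C, under argon
Reagents that add atoms: none
Why: The deprotonated amide nitrogen and the quinoline nitrogen of 14 bind divalent palladium as an N,N-chelate, and acetate-assisted concerted metalation–deprotonation of the methyl group on C2 gives a five-membered alkyl palladacycle fused to the chelate ring. Oxidative addition of 5 raises this to an aryl alkyl complex of tetravalent palladium, C(sp3)–C(sp2) reductive elimination forms the aryl–CH2 bond, and AgOAc takes up the iodide while the acetic acid formed frees the product from the metal. The closest known reaction type is the 8-aminoquinoline-directed β-methyl C–H arylation of aliphatic carboxamides with aryl iodides. No ring is closed and no stereocentre is created; C2 and C3 of 14 are carried through because the broken C–H bond lies on the methyl group and the weakly basic acetate medium should not enolize the amide. Three selectivities are needed: the methyl group over the tertiary C3–H, β over the γ CH2 groups, and one arylation instead of two. The first two follow from the preference of the metalation for primary C–H bonds and for the five-membered over the six-membered palladacycle. The third is secured by limiting 5 to 1.3 equivalents, by the moderate temperature, and by the crowding of the new benzylic CH2 between a tertiary carbon and the chelate. The silyl ether keeps the C4 oxygen from attacking the amide and the benzyl ethers keep both phenols away from the silver salt.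

Step 10
Reactants: 15 (2R,3R)-2-(4-benzyloxy-3-methoxybenzyl)-3-(4-benzyloxy-3,5-dimethoxybenzyl)-4-(tert-butyldimethylsilyloxy)-N-(quinolin-8-yl)butanamide
Product: 17 (3R,4R)-3-(4-benzyloxy-3-methoxybenzyl)-4-(4-benzyloxy-3,5-dimethoxybenzyl)dihydrofuran-2(3H)-one, via hydroxy amide 16 (not isolated)
Conditions: 3 M aq. HCl–THF (1:4), 60 °C
Reagents that add atoms: none
Why: Acid hydrolysis of the silyl ether releases the γ-hydroxy amide, whose hydroxyl attacks the protonated anilide carbonyl in a 5-exo-trig N-to-O acyl transfer (lactonization); the expelled 8-aminoquinoline is held as its salt, which makes the closure irreversible. Acid does not enolize C3, and the trans arrangement is in any case the stable one.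

Step 11
Reactants: 17 (3R,4R)-3-(4-benzyloxy-3-methoxybenzyl)-4-(4-benzyloxy-3,5-dimethoxybenzyl)dihydrofuran-2(3H)-one
Product: 18 (3R,4R)-3-(4-hydroxy-3-methoxybenzyl)-4-(4-hydroxy-3,5-dimethoxybenzyl)dihydrofuran-2(3H)-one
Conditions: H2 (1 atm), Pd/C (10 wt %), EtOAc–EtOH, rt
Reagents that add atoms: none
Why: Catalytic hydrogenolysis of the two aryl benzyl ethers; the lactone and the oxygen-free benzylic C–C bonds are inert and no stereocentre is involved.

## Compound list

1 | 2,6-dimethoxyphenol | COc1cccc(OC)c1O | starting material
2 | 4-iodo-2,6-dimethoxyphenol | COc1cc(I)cc(OC)c1O | intermediate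
3 | 2-(benzyloxy)-5-iodo-1,3-dimethoxybenzene | COc1cc(I)cc(OC)c1OCc1ccccc1 | intermediate
4 | 4-iodo-2-methoxyphenol | COc1cc(I)ccc1O | starting material
5 | 1-(benzyloxy)-4-iodo-2-methoxybenzene | COc1cc(I)ccc1OCc1ccccc1 | intermediate
6 | (2R,3R)-2,3-dimethylsuccinic acid | C[C@@H](C(=O)O)[C@H](C(=O)O)C | starting material
7 | (3R,4R)-3,4-dimethyldihydrofuran-2,5-dione (trans-2,3-dimethylsuccinic anhydride) | C[C@H]1C(=O)OC(=O)[C@@H]1C | intermediate (not isolated)
8 | (2R,3R)-4-methoxy-2,3-dimethyl-4-oxobutanoic acid | C[C@@H](C(=O)OC)[C@H](C(=O)O)C | intermediate
9 | (2R,3R)-2-(4-benzyloxy-3,5-dimethoxybenzyl)-4-methoxy-3-methyl-4-oxobutanoic acid | C[C@@H](C(=O)OC)[C@H](C(=O)O)Cc1cc(OC)c(OCc2ccccc2)c(OC)c1 | intermediate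
10 | methyl (2R,3R)-3-(4-benzyloxy-3,5-dimethoxybenzyl)-4-hydroxy-2-methylbutanoate | C[C@@H](C(=O)OC)[C@H](CO)Cc1cc(OC)c(OCc2ccccc2)c(OC)c1 | intermediate (not isolated)
11 | (3R,4R)-4-(4-benzyloxy-3,5-dimethoxybenzyl)-3-methyldihydrofuran-2(3H)-one | C[C@H]1C(=O)OC[C@@H]1Cc1cc(OC)c(OCc2ccccc2)c(OC)c1 | intermediate
12 | 8-aminoquinoline | Nc1cccc2cccnc12 | starting material
13 | (2R,3R)-3-(4-benzyloxy-3,5-dimethoxybenzyl)-4-hydroxy-2-methyl-N-(quinolin-8-yl)butanamide | C[C@@H](C(=O)Nc1cccc2cccnc12)[C@H](CO)Cc1cc(OC)c(OCc2ccccc2)c(OC)c1 | intermediate
14 | (2R,3R)-3-(4-benzyloxy-3,5-dimethoxybenzyl)-4-(tert-butyldimethylsilyloxy)-2-methyl-N-(quinolin-8-yl)butanamide | C[C@@H](C(=O)Nc1cccc2cccnc12)[C@H](CO[Si](C)(C)C(C)(C)C)Cc1cc(OC)c(OCc2ccccc2)c(OC)c1 | intermediate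
15 | (2R,3R)-2-(4-benzyloxy-3-methoxybenzyl)-3-(4-benzyloxy-3,5-dimethoxybenzyl)-4-(tert-butyldimethylsilyloxy)-N-(quinolin-8-yl)butanamide | COc1cc(C[C@@H](C(=O)Nc2cccc3cccnc23)[C@H](CO[Si](C)(C)C(C)(C)C)Cc2cc(OC)c(OCc3ccccc3)c(OC)c2)ccc1OCc1ccccc1 | intermediate
16 | (2R,3R)-2-(4-benzyloxy-3-methoxybenzyl)-3-(4-benzyloxy-3,5-dimethoxybenzyl)-4-hydroxy-N-(quinolin-8-yl)butanamide | COc1cc(C[C@@H](C(=O)Nc2cccc3cccnc23)[C@H](CO)Cc2cc(OC)c(OCc3ccccc3)c(OC)c2)ccc1OCc1ccccc1 | intermediate (not isolated)
17 | (3R,4R)-3-(4-benzyloxy-3-methoxybenzyl)-4-(4-benzyloxy-3,5-dimethoxybenzyl)dihydrofuran-2(3H)-one | COc1cc(C[C@H]2C(=O)OC[C@@H]2Cc2cc(OC)c(OCc3ccccc3)c(OC)c2)ccc1OCc1ccccc1 | intermediate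
18 | (3R,4R)-3-(4-hydroxy-3-methoxybenzyl)-4-(4-hydroxy-3,5-dimethoxybenzyl)dihydrofuran-2(3H)-one | COc1cc(C[C@H]2C(=O)OC[C@@H]2Cc2cc(OC)c(O)c(OC)c2)ccc1O | target

## Step count and least certain steps

Total step count: 11. Longest linear sequence: 9 steps (steps 1, 2, 5, 6, 7, 8, 9, 10 and 11, from 1 to 18).

Step 9 (key step). The most likely failure is over-arylation: once the first aryl group is in place, the same chelate can metalate the new benzylic CH2 and add a second aryl group. Slow enolization of the amide α-carbon at 100 °C, which would erode the C2 configuration, is the second concern. The fallback changes the directing group to one known to stop after one arylation of a methyl group. It sets out from 11, which would be opened with 2-(methylsulfanyl)aniline and AlMe3 to give (2R,3R)-3-(4-benzyloxy-3,5-dimethoxybenzyl)-4-hydroxy-2-methyl-N-[2-(methylsulfanyl)phenyl]butanamide F1. Silylation with TBSCl and imidazole would give the silyl ether (2R,3R)-3-(4-benzyloxy-3,5-dimethoxybenzyl)-4-(tert-butyldimethylsilyloxy)-2-methyl-N-[2-(methylsulfanyl)phenyl]butanamide F2. Arylation with 5 under Pd(OAc)2 and AgOAc would give (2R,3R)-2-(4-benzyloxy-3-methoxybenzyl)-3-(4-benzyloxy-3,5-dimethoxybenzyl)-4-(tert-butyldimethylsilyloxy)-N-[2-(methylsulfanyl)phenyl]butanamide F3. Aqueous HCl in THF would then cleave the silyl ether and close the lactone with loss of the aniline, returning to the route at 17.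

Step 5. The carboxylate is a weak director and 3 is electron-rich, so slow palladation and slow oxidative addition may let reduction of the aryl iodide and biaryl formation take over. The fallback uses the stronger amide director and then removes it. It sets out from 8, which would be coupled with 12 (acid chloride, then amine) to give methyl (2R,3R)-2,3-dimethyl-4-oxo-4-(quinolin-8-ylamino)butanoate F4. Arylation with 3 under Pd(OAc)2 and AgOAc would give methyl (2R,3R)-3-(4-benzyloxy-3,5-dimethoxybenzyl)-2-methyl-4-oxo-4-(quinolin-8-ylamino)butanoate F5. Boc2O with DMAP would give the activated imide methyl (2R,3R)-3-(4-benzyloxy-3,5-dimethoxybenzyl)-4-[(tert-butoxycarbonyl)(quinolin-8-yl)amino]-2-methyl-4-oxobutanoate F6. Brief treatment with LiOH and H2O2 at 0 °C would cleave the imide selectively and return to the route at 9.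

Step 1. Single-electron oxidation of the electron-rich phenol with radical dimerization, or iodination at a carbon ortho to a methoxy group, may lower the yield of the para iodide. The fallback makes the C–halogen bond by a bromination that is para-selective through the phenoxide, then exchanges the halogen. It sets out from 1, which with NBS and catalytic NaH in CHCl3–MeOH at low temperature would give 4-bromo-2,6-dimethoxyphenol F7. Benzylation (BnBr, K2CO3) would give 2-(benzyloxy)-5-bromo-1,3-dimethoxybenzene F8. A copper-catalysed aromatic Finkelstein exchange (CuI, NaI, trans-N,N'-dimethylcyclohexane-1,2-diamine, dioxane, 110 °C) would return to the route at 3.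

Step 10. The silyl ether should cleave readily, but the acyl transfer from the anilide nitrogen to oxygen may stall at 16 if the hindered amide is not electrophilic enough under aqueous acid. The fallback activates the amide instead of relying on acid catalysis. It sets out from 15, which with Boc2O and DMAP in MeCN would give the N-Boc amide tert-butyl N-[(2R,3R)-2-(4-benzyloxy-3-methoxybenzyl)-3-(4-benzyloxy-3,5-dimethoxybenzyl)-4-(tert-butyldimethylsilyloxy)butanoyl]-N-(quinolin-8-yl)carbamate F9. TBAF in THF would remove the silyl group, and the alkoxide would close onto the twisted imide carbonyl, returning to the route at 17.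

## Further compounds

F1 | step 9 | (2R,3R)-3-(4-benzyloxy-3,5-dimethoxybenzyl)-4-hydroxy-2-methyl-N-[2-(methylsulfanyl)phenyl]butanamide | C[C@@H](C(=O)Nc1ccccc1SC)[C@H](CO)Cc1cc(OC)c(OCc2ccccc2)c(OC)c1
F2 | step 9 | (2R,3R)-3-(4-benzyloxy-3,5-dimethoxybenzyl)-4-(tert-butyldimethylsilyloxy)-2-methyl-N-[2-(methylsulfanyl)phenyl]butanamide | C[C@@H](C(=O)Nc1ccccc1SC)[C@H](CO[Si](C)(C)C(C)(C)C)Cc1cc(OC)c(OCc2ccccc2)c(OC)c1
F3 | step 9 | (2R,3R)-2-(4-benzyloxy-3-methoxybenzyl)-3-(4-benzyloxy-3,5-dimethoxybenzyl)-4-(tert-butyldimethylsilyloxy)-N-[2-(methylsulfanyl)phenyl]butanamide | COc1cc(C[C@@H](C(=O)Nc2ccccc2SC)[C@H](CO[Si](C)(C)C(C)(C)C)Cc2cc(OC)c(OCc3ccccc3)c(OC)c2)ccc1OCc1ccccc1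
F4 | step 5 | methyl (2R,3R)-2,3-dimethyl-4-oxo-4-(quinolin-8-ylamino)butanoate | C[C@@H](C(=O)OC)[C@H](C(=O)Nc1cccc2cccnc12)C
F5 | step 5 | methyl (2R,3R)-3-(4-benzyloxy-3,5-dimethoxybenzyl)-2-methyl-4-oxo-4-(quinolin-8-ylamino)butanoate | C[C@@H](C(=O)OC)[C@H](C(=O)Nc1cccc2cccnc12)Cc1cc(OC)c(OCc2ccccc2)c(OC)c1
F6 | step 5 | methyl (2R,3R)-3-(4-benzyloxy-3,5-dimethoxybenzyl)-4-[(tert-butoxycarbonyl)(quinolin-8-yl)amino]-2-methyl-4-oxobutanoate | C[C@@H](C(=O)OC)[C@H](C(=O)N(C(=O)OC(C)(C)C)c1cccc2cccnc12)Cc1cc(OC)c(OCc2ccccc2)c(OC)c1
F7 | step 1 | 4-bromo-2,6-dimethoxyphenol | COc1cc(Br)cc(OC)c1O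
F8 | step 1 | 2-(benzyloxy)-5-bromo-1,3-dimethoxybenzene | COc1cc(Br)cc(OC)c1OCc1ccccc1
F9 | step 10 | tert-butyl N-[(2R,3R)-2-(4-benzyloxy-3-methoxybenzyl)-3-(4-benzyloxy-3,5-dimethoxybenzyl)-4-(tert-butyldimethylsilyloxy)butanoyl]-N-(quinolin-8-yl)carbamate | COc1cc(C[C@@H](C(=O)N(C(=O)OC(C)(C)C)c2cccc3cccnc23)[C@H](CO[Si](C)(C)C(C)(C)C)Cc2cc(OC)c(OCc3ccccc3)c(OC)c2)ccc1OCc1ccccc1
A1 | alternative 1 | cis-fused 2-(4-hydroxy-3-methoxyphenyl)-6-(4-hydroxy-3,5-dimethoxyphenyl)-3,7-dioxabicyclo[3.3.0]octan-8-one | COc1cc([C@H]2OC[C@H]3[C@@H]2C(=O)O[C@@H]3c2cc(OC)c(O)c(OC)c2)ccc1O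
A2 | alternative 1 | ferulic acid, (E)-3-(4-hydroxy-3-methoxyphenyl)prop-2-enoic acid | COc1cc(/C=C/C(=O)O)ccc1O
A3 | alternative 1 | sinapyl alcohol, (E)-4-(3-hydroxyprop-1-enyl)-2,6-dimethoxyphenol | COc1cc(/C=C/CO)cc(OC)c1O
A4 | alternative 2 | (3R,4R)-3-(4-benzyloxy-3-methoxybenzyl)-4-(4-hydroxy-3,5-dimethoxybenzyl)dihydrofuran-2(3H)-one | COc1cc(C[C@H]2COC(=O)[C@@H]2Cc2ccc(OCc3ccccc3)c(OC)c2)cc(OC)c1O
A5 | alternative 2 | 1,3-dimethoxyacetone | COCC(=O)COC
A6 | alternative 2 | N-[2-{[(3R,4R)-4-(4-benzyloxy-3-methoxybenzyl)-5-oxotetrahydrofuran-3-yl]methyl}-3-(dimethylamino)prop-2-enylidene]-N-methylmethanaminium hexafluorophosphate | COc1cc(C[C@H]2C(=O)OC[C@@H]2CC(C=[N+](C)C)=CN(C)C)ccc1OCc1ccccc1.F[P-](F)(F)(F)(F)F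
A7 | alternative 2 | 3-[(3R,4R)-4-(4-benzyloxy-3-methoxybenzyl)-5-oxotetrahydrofuran-3-yl]propanoic acid | COc1cc(C[C@H]2C(=O)OC[C@@H]2CCC(=O)O)ccc1OCc1ccccc1
A8 | alternative 3 | methyl 3-(4-benzyloxy-3-methoxyphenyl)-2-[(4S,5R)-5-(4-benzyloxy-3,5-dimethoxyphenyl)-2,2-dimethyl-1-oxa-2-silacyclopentan-4-yl]propanoate (both epimers at the ester α-carbon) | COC(=O)C(Cc1ccc(OCc2ccccc2)c(OC)c1)[C@@H]1C[Si](C)(C)O[C@H]1c1cc(OC)c(OCc2ccccc2)c(OC)c1
A9 | alternative 3 | methyl (4R)-2-(4-benzyloxy-3-methoxybenzyl)-4-(4-benzyloxy-3,5-dimethoxyphenyl)-4-{[(bromomethyl)dimethylsilyl]oxy}but-2-enoate (alkene geometry not specified) | COC(=O)C(Cc1ccc(OCc2ccccc2)c(OC)c1)=C[C@@H](O[Si](C)(C)CBr)c1cc(OC)c(OCc2ccccc2)c(OC)c1
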